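**Retrosynthetic overview**
- The C8 ketone is made last by forming the C8–O bond: CO2-relayed, 19-OH-directed hydration of the 7,8-alkyne of a C40 triol-yne, through a transient six-membered enol carbonate.
- The C40 triol-yne comes from a Wittig reaction (C11=C12) between a C25 ε-phosphonium salt and a C15 lactol (masked hydroxy-enal).
- The C15 lactol comes from a Sonogashira coupling (C8–C9) of a ring A enyne (actinol + ethynyl Grignard) with 4-bromofuran-2(5H)-one; the butenolide ring fixes the C9=C10 geometry and tells C19 from C11.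
- The C25 salt comes from a C15 ε-phosphonium salt plus the C10 dialdehyde; the C15 salt comes from (R)-α-ionone by HWE olefination, allylic oxidation and CBS reduction (sets C3').
- Rings: ring A (β-ring) and ring B (ε-ring) are bought; no carbocycle is built. The only ring formed is the transient cyclic carbonate, opened in the same pot.

Assumption: the target is all-E (3R,3'R,6'R)-siphonaxanthin; carotenoid numbering is used in comments; (4R,6R)-actinol and (R)-α-ionone are bought as single enantiomers.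

**Route**

Step 1
Reactants: 1 (4R,6R)-4-hydroxy-2,2,6-trimethylcyclohexanone (actinol); 2 ethynylmagnesium bromide
Product: 3 (4R,6R)-1-ethynyl-2,2,6-trimethylcyclohexane-1,4-diol (C1 epimers)
Conditions: 2 (3 equiv), THF, 0 °C → rt; aq. NH4Cl
Reagents that add atoms: none
Why: Grignard 1,2-addition of the small acetylide to the hindered ketone after deprotonation of the 4-OH; the new C1 centre is removed in step 2 and the carbinol centre (future C3, R) is untouched.

Step 2
Reactants: 3 (4R,6R)-1-ethynyl-2,2,6-trimethylcyclohexane-1,4-diol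
Product: 5 (R)-4-ethynyl-3,5,5-trimethylcyclohex-3-en-1-yl acetate, via secondary monoacetate 4 (not isolated)
Conditions: Ac2O (1.2 equiv), pyridine, 4-(dimethylamino)pyridine (5 mol%), 0 °C → rt; then POCl3 (3 equiv), 90 °C
Reagents that add atoms: acetic anhydride, CC(=O)OC(C)=O
Why: Chemoselective acylation of the secondary over the tertiary propargylic alcohol, then POCl3/pyridine dehydration toward the only β-hydrogen gives the tetrasubstituted conjugated enyne; the acetate-bearing stereocentre is not involved.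

Step 3
Reactants: 5 (R)-4-ethynyl-3,5,5-trimethylcyclohex-3-en-1-yl acetate; 6 4-bromofuran-2(5H)-one
Product: 7 4-{[(R)-4-acetoxy-2,6,6-trimethylcyclohex-1-en-1-yl]ethynyl}furan-2(5H)-one
Conditions: PdCl2(PPh3)2 (3 mol%), CuI (6 mol%), Et3N (3 equiv), THF, 25 °C
Reagents that add atoms: none
Why: Sonogashira coupling of the terminal alkyne with the activated β-bromo enoate forms C8–C9; the ring double bond of the butenolide holds the future C19 cis to C11, which is the chain geometry of the target at C9=C10 (a tertiary amine is used so that no amine addition–elimination at the bromide occurs).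

Step 4
Reactants: 7 4-{[(R)-4-acetoxy-2,6,6-trimethylcyclohex-1-en-1-yl]ethynyl}furan-2(5H)-one
Product: 8 4-{[(R)-4-hydroxy-2,6,6-trimethylcyclohex-1-en-1-yl]ethynyl}-2,5-dihydrofuran-2-ol (anomers)
Conditions: i-Bu2AlH (3.5 equiv), CH2Cl2, −78 °C; MeOH, then aq. KNaC4H4O6; no acid, used crude at once
Reagents that add atoms: none
Why: Low-temperature i-Bu2AlH 1,2-reduction of the lactone stops at the aluminium lactolate and the same reagent removes the acetate, giving the lactol as a masked (Z)-4-hydroxy-enal in which C11 (aldehyde level) and C19 (alcohol level) are differentiated.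

Step 5
Reactants: 9 (R)-α-ionone; 10 triethyl phosphonoacetate
Product: 12 ethyl (2E,4E)-3-methyl-5-[(1R)-2,6,6-trimethylcyclohex-2-en-1-yl]penta-2,4-dienoate, via sodium phosphonate carbanion 11 (not isolated)
Conditions: NaH (1.15 equiv), 10 (1.2 equiv), THF, 0 → 45 °C; minor (2Z) isomer removed on silica
Reagents that add atoms: none
Why: Horner–Wadsworth–Emmons olefination of the methyl ketone, E-selective; the stabilised phosphonate anion is too weak a base to remove the γ-hydrogen, so C6' (R) is kept.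

Step 6
Reactants: 12 ethyl (2E,4E)-3-methyl-5-[(1R)-2,6,6-trimethylcyclohex-2-en-1-yl]penta-2,4-dienoate
Product: 13 ethyl (2E,4E)-3-methyl-5-[(1R)-2,6,6-trimethyl-4-oxocyclohex-2-en-1-yl]penta-2,4-dienoate
Conditions: t-BuOOH (70% aq.), aq. NaOCl, K2CO3, MeCN, −5 → 0 °C
Reagents that add atoms: tert-butyl hydroperoxide, CC(C)(C)OO
Why: Radical allylic oxidation (tert-butylperoxyl chain) of the ring CH2 next to the trisubstituted alkene gives the enone; the C6'–H is shielded by the gem-dimethyl group and the cold, weakly basic medium avoids γ-epimerisation.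

Step 7
Reactants: 13 ethyl (2E,4E)-3-methyl-5-[(1R)-2,6,6-trimethyl-4-oxocyclohex-2-en-1-yl]penta-2,4-dienoate
Product: 14 ethyl (2E,4E)-5-[(1R,4R)-4-hydroxy-2,6,6-trimethylcyclohex-2-en-1-yl]-3-methylpenta-2,4-dienoate
Conditions: (S)-1-methyl-3,3-diphenyltetrahydro-1H,3H-pyrrolo[1,2-c][1,3,2]oxazaborole ((S)-Me-CBS, 20 mol%), catecholborane (1.5 equiv), toluene, −78 °C
Reagents that add atoms: none
Why: Corey–Bakshi–Shibata reduction; catalyst-controlled hydride delivery to the ring enone (alkenyl arm as the large group) sets C3' as R, trans to the side chain, with clean 1,2-selectivity and no reaction at the dienoate.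

Step 8
Reactants: 14 ethyl (2E,4E)-5-[(1R,4R)-4-hydroxy-2,6,6-trimethylcyclohex-2-en-1-yl]-3-methylpenta-2,4-dienoate
Product: 15 (2E,4E)-5-[(1R,4R)-4-hydroxy-2,6,6-trimethylcyclohex-2-en-1-yl]-3-methylpenta-2,4-dien-1-ol
Conditions: i-Bu2AlH (3.5 equiv), CH2Cl2, −78 → −20 °C; aq. KNaC4H4O6
Reagents that add atoms: none
Why: i-Bu2AlH 1,2-reduction of the conjugated ester to the primary allylic alcohol; no stereocentre is touched.

Step 9
Reactants: 15 (2E,4E)-5-[(1R,4R)-4-hydroxy-2,6,6-trimethylcyclohex-2-en-1-yl]-3-methylpenta-2,4-dien-1-ol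
Product: 16 [(2E,4E)-5-((1R,4R)-4-hydroxy-2,6,6-trimethylcyclohex-2-en-1-yl)-3-methylpenta-2,4-dienyl]triphenylphosphonium bromide
Conditions: PPh3·HBr (1.05 equiv), MeOH, 0 → 25 °C, dark
Reagents that add atoms: triphenylphosphine hydrobromide, [Br-].c1ccc(cc1)[PH+](c1ccccc1)c1ccccc1
Why: Classical Wittig-salt formation by acid-mediated SN1 substitution; the dienylic primary alcohol ionises to a pentadienyl cation that PPh3 captures at the primary terminus, far faster than the isolated ring allylic alcohol ionises.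

Step 10
Reactants: 16 C15 ε-phosphonium bromide; 17 (2E,4E,6E)-2,7-dimethylocta-2,4,6-trienedial
Product: 19 (2E,4E,6E,8E,10E,12E)-13-[(1R,4R)-4-hydroxy-2,6,6-trimethylcyclohex-2-en-1-yl]-2,7,11-trimethyltrideca-2,4,6,8,10,12-hexaenal, via C15 ylide 18 (not isolated)
Conditions: 17 (1.5 equiv), 1,2-epoxybutane, EtOH, reflux, dark; crystallisation
Reagents that add atoms: none
Why: Wittig olefination under neutral epoxide conditions forms C11'=C12'; mono-condensation is selective because the product polyenal is less electrophilic than the dialdehyde, and the hindered 11'Z isomer equilibrates to E at reflux.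

Step 11
Reactants: 19 C25 ε-apo-aldehyde
Product: 20 (2E,4E,6E,8E,10E,12E)-13-[(1R,4R)-4-hydroxy-2,6,6-trimethylcyclohex-2-en-1-yl]-2,7,11-trimethyltrideca-2,4,6,8,10,12-hexaen-1-ol
Conditions: NaBH4, MeOH/THF, 0 °C, dark
Reagents that add atoms: none
Why: Chemoselective 1,2-hydride reduction of the polyenal to the primary allylic alcohol.

Step 12
Reactants: 20 C25 ε-apo-alcohol
Product: 21 [(2E,4E,6E,8E,10E,12E)-13-((1R,4R)-4-hydroxy-2,6,6-trimethylcyclohex-2-en-1-yl)-2,7,11-trimethyltrideca-2,4,6,8,10,12-hexaenyl]triphenylphosphonium bromide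
Conditions: PPh3·HBr (1.05 equiv), MeOH/CH2Cl2, 0 °C, dark, Ar
Reagents that add atoms: triphenylphosphine hydrobromide, [Br-].c1ccc(cc1)[PH+](c1ccccc1)c1ccccc1
Why: Wittig-salt formation as for retinyl salts, by SN1 ionisation of the polyenylic alcohol and capture by PPh3 at the primary terminus, which keeps full conjugation; one equivalent of acid at 0 °C spares the ring allylic alcohol.

Step 13
Reactants: 21 C25 ε-phosphonium bromide; 8 C15 lactol
Product: 24 (3R,3'R,6'R)-7,8-didehydro-β,ε-carotene-3,19,3'-triol, via C25 ylide 22 (not isolated), via open-chain hydroxy enal 23 (not isolated)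
Conditions: 21, NaN(SiMe3)2 (2.1 equiv), THF, −78 °C; add 8 (1.3 equiv) pre-treated with NaN(SiMe3)2 (2.0 equiv); −78 → 0 °C, dark; then EtOAc, reflux, 2 h
Reagents that add atoms: none
Why: Wittig olefination of the ring-opened lactolate forms C11=C12 and frees the 19-OH; the C9=C10 geometry is inherited from the butenolide, and brief heating converts the hindered 11Z isomer to 11E without touching C9=C10.

Step 14
Reactants: 24 (3R,3'R,6'R)-7,8-didehydro-β,ε-carotene-3,19,3'-triol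
Product: 26 (3R,3'R,6'R)-3,19,3'-trihydroxy-7,8-dihydro-β,ε-caroten-8-one (siphonaxanthin), via cyclic enol carbonate 25 (not isolated)
Conditions: CO2 (10 bar), AgOAc (10 mol%), 1,8-diazabicyclo[5.4.0]undec-7-ene (DBU, 1.5 equiv), MeCN/CH2Cl2, 25 °C, dark; vent; then MeOH, K2CO3 (0.2 equiv), 0 → 25 °C
Reagents that add atoms: carbon dioxide, O=C=O
Why: Proposed new method: CO2 acts as a traceless oxygen-delivery group, since DBU/CO2 turns the primary 19-OH into an alkyl carbonate anion (the 3- and 3'-carbonates form reversibly but have no alkyne in reach), monovalent silver π-activates the 7,8-alkyne, and the carbonate oxygen adds anti in a 6-exo-dig mode to C8, which is the only carbon reachable through a six-membered transition state and also the alkyne terminus whose positive charge is stabilised by the polyene; protodeargentation gives enol carbonate 25, and methanolysis releases the C8 ketone (kinetic C7 protonation of the dienol keeps the ring double bond at C5=C6) and the free 19-OH; the closest known reaction type is the silver-catalysed carboxylative 5-exo-dig cyclisation of propargylic alcohols with CO2 to α-alkylidene cyclic carbonates and their solvolysis to α-hydroxy ketones, which has not been shown for 6-exo closure of a 2-alkynyl allylic alcohol or on a carotenoid polyene.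

**Compound list**

1 | (4R,6R)-4-hydroxy-2,2,6-trimethylcyclohexanone (actinol) | O=C1[C@H](C)C[C@@H](O)CC1(C)C | starting material
2 | ethynylmagnesium bromide | C#C[Mg]Br | starting material
3 | (4R,6R)-1-ethynyl-2,2,6-trimethylcyclohexane-1,4-diol (C1 epimers) | C#CC1(O)[C@H](C)C[C@@H](O)CC1(C)C | intermediate
4 | (4R,6R)-1-ethynyl-1-hydroxy-2,2,6-trimethylcyclohexan-4-yl acetate (secondary monoacetate) | C#CC1(O)[C@H](C)C[C@@H](OC(C)=O)CC1(C)C | intermediate (not isolated)
5 | (R)-4-ethynyl-3,5,5-trimethylcyclohex-3-en-1-yl acetate | C#CC1=C(C)C[C@@H](OC(C)=O)CC1(C)C | intermediate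
6 | 4-bromofuran-2(5H)-one | O=C1OCC(Br)=C1 | starting material
7 | 4-{[(R)-4-acetoxy-2,6,6-trimethylcyclohex-1-en-1-yl]ethynyl}furan-2(5H)-one | O=C1OCC(C#CC2=C(C)C[C@@H](OC(C)=O)CC2(C)C)=C1 | intermediate
8 | 4-{[(R)-4-hydroxy-2,6,6-trimethylcyclohex-1-en-1-yl]ethynyl}-2,5-dihydrofuran-2-ol (anomers) | OC1OCC(C#CC2=C(C)C[C@@H](O)CC2(C)C)=C1 | intermediate
9 | (R)-α-ionone, (E)-4-[(1R)-2,6,6-trimethylcyclohex-2-en-1-yl]but-3-en-2-one | CC1=CCCC(C)(C)[C@H]1/C=C/C(C)=O | starting material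
10 | triethyl phosphonoacetate | CCOC(=O)CP(=O)(OCC)OCC | starting material
11 | sodium (diethoxyphosphoryl)(ethoxycarbonyl)methanide | CCOC(=O)[CH-]P(=O)(OCC)OCC.[Na+] | intermediate (not isolated)
12 | ethyl (2E,4E)-3-methyl-5-[(1R)-2,6,6-trimethylcyclohex-2-en-1-yl]penta-2,4-dienoate | CC1=CCCC(C)(C)[C@H]1/C=C/C(C)=C/C(=O)OCC | intermediate
13 | ethyl (2E,4E)-3-methyl-5-[(1R)-2,6,6-trimethyl-4-oxocyclohex-2-en-1-yl]penta-2,4-dienoate | CC1=CC(=O)CC(C)(C)[C@H]1/C=C/C(C)=C/C(=O)OCC | intermediate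
14 | ethyl (2E,4E)-5-[(1R,4R)-4-hydroxy-2,6,6-trimethylcyclohex-2-en-1-yl]-3-methylpenta-2,4-dienoate | CC1=C[C@H](O)CC(C)(C)[C@H]1/C=C/C(C)=C/C(=O)OCC | intermediate
15 | (2E,4E)-5-[(1R,4R)-4-hydroxy-2,6,6-trimethylcyclohex-2-en-1-yl]-3-methylpenta-2,4-dien-1-ol | CC1=C[C@H](O)CC(C)(C)[C@H]1/C=C/C(C)=C/CO | intermediate
16 | [(2E,4E)-5-((1R,4R)-4-hydroxy-2,6,6-trimethylcyclohex-2-en-1-yl)-3-methylpenta-2,4-dienyl]triphenylphosphonium bromide | CC1=C[C@H](O)CC(C)(C)[C@H]1/C=C/C(C)=C/C[P+](c1ccccc1)(c1ccccc1)c1ccccc1.[Br-] | intermediate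
17 | (2E,4E,6E)-2,7-dimethylocta-2,4,6-trienedial | O=C/C(C)=C/C=C/C=C(C)/C=O | starting material
18 | C15 ylide from 16 | CC1=C[C@H](O)CC(C)(C)[C@H]1/C=C/C(C)=C/C=P(c1ccccc1)(c1ccccc1)c1ccccc1 | intermediate (not isolated)
19 | (2E,4E,6E,8E,10E,12E)-13-[(1R,4R)-4-hydroxy-2,6,6-trimethylcyclohex-2-en-1-yl]-2,7,11-trimethyltrideca-2,4,6,8,10,12-hexaenal | CC1=C[C@H](O)CC(C)(C)[C@H]1/C=C/C(C)=C/C=C/C(C)=C/C=C/C=C(C)/C=O | intermediate
20 | (2E,4E,6E,8E,10E,12E)-13-[(1R,4R)-4-hydroxy-2,6,6-trimethylcyclohex-2-en-1-yl]-2,7,11-trimethyltrideca-2,4,6,8,10,12-hexaen-1-ol | CC1=C[C@H](O)CC(C)(C)[C@H]1/C=C/C(C)=C/C=C/C(C)=C/C=C/C=C(C)/CO | intermediate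
21 | [(2E,4E,6E,8E,10E,12E)-13-((1R,4R)-4-hydroxy-2,6,6-trimethylcyclohex-2-en-1-yl)-2,7,11-trimethyltrideca-2,4,6,8,10,12-hexaenyl]triphenylphosphonium bromide | CC1=C[C@H](O)CC(C)(C)[C@H]1/C=C/C(C)=C/C=C/C(C)=C/C=C/C=C(C)/C[P+](c1ccccc1)(c1ccccc1)c1ccccc1.[Br-] | intermediate
22 | C25 ylide from 21 | CC1=C[C@H](O)CC(C)(C)[C@H]1/C=C/C(C)=C/C=C/C(C)=C/C=C/C=C(C)/C=P(c1ccccc1)(c1ccccc1)c1ccccc1 | intermediate (not isolated)
23 | (Z)-4-hydroxy-3-{[(R)-4-hydroxy-2,6,6-trimethylcyclohex-1-en-1-yl]ethynyl}but-2-enal (open form of 8, present as its sodium alkoxide) | O=C/C=C(\CO)C#CC1=C(C)C[C@@H](O)CC1(C)C | intermediate (not isolated)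
24 | (3R,3'R,6'R)-7,8-didehydro-β,ε-carotene-3,19,3'-triol (CH2OH at C9 cis to C11) | CC1=C[C@H](O)CC(C)(C)[C@H]1/C=C/C(C)=C/C=C/C(C)=C/C=C/C=C(C)/C=C/C=C(\CO)C#CC1=C(C)C[C@@H](O)CC1(C)C | intermediate
25 | (7Z)-(3R,3'R,6'R)-β,ε-carotene-3,8,19,3'-tetrol 8,19-cyclic carbonate | CC1=C[C@H](O)CC(C)(C)[C@H]1/C=C/C(C)=C/C=C/C(C)=C/C=C/C=C(C)/C=C/C=C(\COC(=O)O2)/C2=C/C1=C(C)C[C@@H](O)CC1(C)C | intermediate (not isolated)
26 | (3R,3'R,6'R)-3,19,3'-trihydroxy-7,8-dihydro-β,ε-caroten-8-one (siphonaxanthin) | CC1=C[C@H](O)CC(C)(C)[C@H]1/C=C/C(C)=C/C=C/C(C)=C/C=C/C=C(C)/C=C/C=C(\CO)C(=O)CC1=C(C)C[C@@H](O)CC1(C)C | target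

**Totals and risks**

Total step count: 14 (4 for the ring A branch, 8 for the ring B branch, 2 for the endgame). Longest linear sequence: 10 steps (9 → 26, steps 5–14).

Steps most likely to fail:

Step 14 (the new CO2-relayed hydration). The risks are slow 6-exo closure, competing direct 5-endo-dig attack of the free 19-OH on C7 (furan-type product, wrong regiochemistry) and polyene sensitivity to silver. The fallback uses only known chemistry, brings the C8 oxygen in as a carbinol through a C–C bond, and oxidises it late. It sets out from 5 (with 6 and 21) and comes back at 26.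
- Hydroboration of 5 with dicyclohexylborane (Cy2BH) and NaBO3·4H2O oxidation gives (R)-3,5,5-trimethyl-4-(2-oxoethyl)cyclohex-3-en-1-yl acetate F5.
- Nozaki–Hiyama–Kishi coupling of F5 with 6 (CrCl2, NiCl2 cat., DMF) gives 4-[1-hydroxy-2-((R)-4-acetoxy-2,6,6-trimethylcyclohex-1-en-1-yl)ethyl]furan-2(5H)-one F6 (C8 epimers).
- Et3SiCl/imidazole gives the triethylsilyl ether F7.
- i-Bu2AlH at −78 °C gives the lactol 4-[2-((R)-4-hydroxy-2,6,6-trimethylcyclohex-1-en-1-yl)-1-(triethylsilyloxy)ethyl]-2,5-dihydrofuran-2-ol F8.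
- Wittig reaction of F8 with the ylide 22 from 21 (as in step 13) gives (3R,3'R,6'R)-8-(triethylsilyloxy)-7,8-dihydro-β,ε-carotene-3,19,3'-triol F9.
- Ac2O/pyridine gives the 3,19,3'-triacetate F10.
- HF·pyridine in pyridine/THF gives (3R,3'R,6'R)-7,8-dihydro-β,ε-carotene-3,8,19,3'-tetrol 3,19,3'-triacetate F11.
- MnO2 in CH2Cl2 oxidises the only free (allylic) hydroxyl to siphonaxanthin 3,19,3'-triacetate F12.
- K2CO3/MeOH gives 26.

Step 12 (C25 phosphonium salt: the hexaenyl cation can eliminate or attack the ring allylic alcohol). The fallback reverses the polarity of the last olefination. It sets out from 7 and 19, comes back at 24, and bypasses 8 and 20–23.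
- Exhaustive i-Bu2AlH reduction of 7 (5 equiv, −78 → 0 °C) gives (Z)-2-{[(R)-4-hydroxy-2,6,6-trimethylcyclohex-1-en-1-yl]ethynyl}but-2-ene-1,4-diol F3.
- PPh3·HBr (1 equiv, MeOH, 0 °C) ionises only the C11 hydroxyl (its cation is conjugated with the enyne) and gives [(Z)-3-(hydroxymethyl)-5-((R)-4-hydroxy-2,6,6-trimethylcyclohex-1-en-1-yl)pent-2-en-4-ynyl]triphenylphosphonium bromide F4.
- Wittig reaction of F4 with aldehyde 19 (NaOMe, MeOH/CH2Cl2, then brief reflux in EtOAc) gives 24.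
- Price: the C9=C10 geometry may partly scramble at the allyl cation stage, so the 9-isomers must be separated.

Step 7 (catalyst and substrate may be mismatched, giving poor selectivity at C3'). The fallback is substrate-controlled reduction followed by stereoinversion. It sets out from 13 and comes back at 14.
- Luche reduction (NaBH4, CeCl3·7H2O, MeOH, −20 °C) and chromatography give, beside 14 itself, the cis isomer ethyl (2E,4E)-5-[(1R,4S)-4-hydroxy-2,6,6-trimethylcyclohex-2-en-1-yl]-3-methylpenta-2,4-dienoate F1.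
- Mitsunobu esterification of F1 (4-nitrobenzoic acid, PPh3, diisopropyl azodicarboxylate) inverts C3' and gives ethyl (2E,4E)-3-methyl-5-[(1R,4R)-2,6,6-trimethyl-4-(4-nitrobenzoyloxy)cyclohex-2-en-1-yl]penta-2,4-dienoate F2.
- K2CO3/EtOH cleaves F2 to 14.

**Further compounds**

F1 | step 7 | ethyl (2E,4E)-5-[(1R,4S)-4-hydroxy-2,6,6-trimethylcyclohex-2-en-1-yl]-3-methylpenta-2,4-dienoate | CC1=C[C@@H](O)CC(C)(C)[C@H]1/C=C/C(C)=C/C(=O)OCC
F2 | step 7 | ethyl (2E,4E)-3-methyl-5-[(1R,4R)-2,6,6-trimethyl-4-(4-nitrobenzoyloxy)cyclohex-2-en-1-yl]penta-2,4-dienoate | CC1=C[C@H](OC(=O)c2ccc(cc2)[N+](=O)[O-])CC(C)(C)[C@H]1/C=C/C(C)=C/C(=O)OCC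
F3 | step 12 | (Z)-2-{[(R)-4-hydroxy-2,6,6-trimethylcyclohex-1-en-1-yl]ethynyl}but-2-ene-1,4-diol | OC/C=C(\CO)C#CC1=C(C)C[C@@H](O)CC1(C)C
F4 | step 12 | [(Z)-3-(hydroxymethyl)-5-((R)-4-hydroxy-2,6,6-trimethylcyclohex-1-en-1-yl)pent-2-en-4-ynyl]triphenylphosphonium bromide | OC/C(C#CC1=C(C)C[C@@H](O)CC1(C)C)=C\C[P+](c1ccccc1)(c1ccccc1)c1ccccc1.[Br-]
F5 | step 14 | (R)-3,5,5-trimethyl-4-(2-oxoethyl)cyclohex-3-en-1-yl acetate | O=CCC1=C(C)C[C@@H](OC(C)=O)CC1(C)C
F6 | step 14 | 4-[1-hydroxy-2-((R)-4-acetoxy-2,6,6-trimethylcyclohex-1-en-1-yl)ethyl]furan-2(5H)-one (C8 epimers) | O=C1OCC(C(O)CC2=C(C)C[C@@H](OC(C)=O)CC2(C)C)=C1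
F7 | step 14 | 4-[2-((R)-4-acetoxy-2,6,6-trimethylcyclohex-1-en-1-yl)-1-(triethylsilyloxy)ethyl]furan-2(5H)-one | O=C1OCC(C(O[Si](CC)(CC)CC)CC2=C(C)C[C@@H](OC(C)=O)CC2(C)C)=C1
F8 | step 14 | 4-[2-((R)-4-hydroxy-2,6,6-trimethylcyclohex-1-en-1-yl)-1-(triethylsilyloxy)ethyl]-2,5-dihydrofuran-2-ol | OC1OCC(C(O[Si](CC)(CC)CC)CC2=C(C)C[C@@H](O)CC2(C)C)=C1
F9 | step 14 | (3R,3'R,6'R)-8-(triethylsilyloxy)-7,8-dihydro-β,ε-carotene-3,19,3'-triol (C8 epimers) | CC1=C[C@H](O)CC(C)(C)[C@H]1/C=C/C(C)=C/C=C/C(C)=C/C=C/C=C(C)/C=C/C=C(\CO)C(O[Si](CC)(CC)CC)CC1=C(C)C[C@@H](O)CC1(C)C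
F10 | step 14 | (3R,3'R,6'R)-8-(triethylsilyloxy)-7,8-dihydro-β,ε-carotene-3,19,3'-triyl triacetate | CC1=C[C@H](OC(C)=O)CC(C)(C)[C@H]1/C=C/C(C)=C/C=C/C(C)=C/C=C/C=C(C)/C=C/C=C(\COC(C)=O)C(O[Si](CC)(CC)CC)CC1=C(C)C[C@@H](OC(C)=O)CC1(C)C
F11 | step 14 | (3R,3'R,6'R)-7,8-dihydro-β,ε-carotene-3,8,19,3'-tetrol 3,19,3'-triacetate (C8 epimers) | CC1=C[C@H](OC(C)=O)CC(C)(C)[C@H]1/C=C/C(C)=C/C=C/C(C)=C/C=C/C=C(C)/C=C/C=C(\COC(C)=O)C(O)CC1=C(C)C[C@@H](OC(C)=O)CC1(C)C
F12 | step 14 | siphonaxanthin 3,19,3'-triacetate | CC1=C[C@H](OC(C)=O)CC(C)(C)[C@H]1/C=C/C(C)=C/C=C/C(C)=C/C=C/C=C(C)/C=C/C=C(\COC(C)=O)C(=O)CC1=C(C)C[C@@H](OC(C)=O)CC1(C)C
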